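**Plan**
- Retrosynthetic cuts: the acid goes back to its methyl ester; the C9=C10 bond of the side chain is cut (Julia–Kocienski) into a ring-bearing tetrazolyl sulfone and (2E,4E)-hepta-2,4-dienal; the dioxolane is cut at C4–C5 and at C3–O2.
- Enabling feature: the 1,2-dioxolane consists of a ketone-derived C5(Me)(chain)–O1–O2 unit bridged by C4–C3. C4, C3, the C3 methyl and the CH2CO2H arm map onto methyl 3-methylbut-3-enoate, so the ring is one peroxycarbenium ion plus one alkene.
- Forward order: a C12 chloroalkene (1-bromo-8-chlorooctane plus methallyl Grignard) is ozonised in methanol and silylated; the only ring closes in step 4; the chain-end chloride then becomes the sulfone, the triene is joined last and the ester is hydrolysed.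
- Stereochemistry: C3 and C5 are both created in step 4 under a chiral counter-anion (trans relation and absolute sense). 11E,13E come from the dienal and 9E from the olefination; both centres are quaternary and cannot epimerise later.

Key step: step 4

Assumption: which antipode of the chiral acid leads to the (3R,5S) series cannot be predicted; it is fixed by a first run with stereochemical correlation, and the route is written for that antipode.

Step 1
Reactants: 1 1-bromo-8-chlorooctane; 2 2-methylallylmagnesium chloride (THF solution)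
Product: 3 11-chloro-2-methylundec-1-ene
Conditions: Li2CuCl4 (3 mol %), THF, –10 → 0 °C
Reagents that add atoms: none
Why: Copper-catalysed Grignard cross-coupling of an allylic magnesium reagent with a primary alkyl bromide is selective for C–Br over C–Cl, so the chloride survives as the latent handle for the sulfone.

Step 2
Reactants: 3 11-chloro-2-methylundec-1-ene
Product: 5 11-chloro-2-hydroperoxy-2-methoxyundecane, via carbonyl oxide 4 (not isolated)
Conditions: O3, CH2Cl2/MeOH (4:1), –78 °C; N2 purge, no reductant, concentrate cold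
Reagents that add atoms: ozone, O=[O+][O-]; methanol, CO
Why: Ozonolysis of a 1,1-disubstituted alkene in methanol (Criegee mechanism) should release formaldehyde and the more substituted carbonyl oxide 4, which methanol traps as the α-methoxy hydroperoxide, the alkyl chloride being inert to ozone.

Step 3
Reactants: 5 11-chloro-2-hydroperoxy-2-methoxyundecane
Product: 6 [(11-chloro-2-methoxyundecan-2-yl)peroxy]triethylsilane
Conditions: Et3SiCl, imidazole, DMF, 0 °C
Reagents that add atoms: chlorotriethylsilane, CC[Si](Cl)(CC)CC
Why: O-silylation of the hydroperoxide with a silyl chloride and imidazole is a standard protection that leaves the tertiary ketal untouched and provides the silyl peroxyketal needed for ionisation.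

Step 4
Reactants: 6 [(11-chloro-2-methoxyundecan-2-yl)peroxy]triethylsilane; 7 methyl 3-methylbut-3-enoate
Product: 10 methyl 2-[(3R,5S)-5-(9-chlorononyl)-3,5-dimethyl-1,2-dioxolan-3-yl]acetate, via peroxycarbenium ion 8 (not isolated), via tertiary carbocation 9 (not isolated)
Conditions: chiral imidodiphosphorimidate acid HN[P(=NSO2CF3)(O2C20H10Ar2)]2, Ar = 3,5-(CF3)2C6H3, built on 3,3'-diaryl-BINOL (5 mol %), 7 (3 equiv), CH2Cl2, 4 Å MS, –78 °C; chromatography
Reagents that add atoms: none
Why: Proposed new method: the closest known reaction is the SnCl4-promoted [3+2] annulation of triethylsilyl peroxyketals with alkenes, which gives racemic 1,2-dioxolanes, and here the achiral Lewis acid is replaced by the silylated form of a confined chiral imidodiphosphorimidate acid, an ion-pair catalyst type known to control additions to oxocarbenium ions generated from acetals. The acid or its Et3Si form removes methoxide from 6 (leaving as Et3SiOMe) to give peroxycarbenium ion 8 paired with the chiral anion, the methylene terminus of 7 adds to C5 (C4–C5 bond) to give tertiary cation 9, and the silylated peroxide oxygen captures C3 (C3–O2 bond) while handing Et3Si+ back to the anion, so the silyl Lewis acid should turn over. The ring therefore closes stepwise, by collapse of the internal peroxide oxygen onto a free tertiary carbenium centre to form the five-membered ring, a cation–heteroatom recombination that is not bound by the geometric limits of closures onto π bonds. C5 is set in the C–C bond formation, where the anion pocket must tell the methyl group from the long chain on the planar cation (the discrimination such anions achieve in Mukaiyama aldol additions to methyl alkyl ketones), and C3 is set in the ring closure, where the ion pair and the preference to keep the ester arm and the chain on opposite faces should favour the trans (3R,5S) isomer. The step needs Markovnikov regioselectivity, secured by the 1,1-disubstituted alkene through the tertiary cation, and ring closure faster than proton loss from 9, secured by the peroxide oxygen placed 1,3 to the cation; any cis isomer is a diastereomer and would be removed by chromatography.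

Step 5
Reactants: 10 methyl 2-[(3R,5S)-5-(9-chlorononyl)-3,5-dimethyl-1,2-dioxolan-3-yl]acetate
Product: 11 methyl 2-[(3R,5S)-3,5-dimethyl-5-[9-[(1-phenyl-1H-tetrazol-5-yl)sulfanyl]nonyl]-1,2-dioxolan-3-yl]acetate
Conditions: 1-phenyl-1H-tetrazole-5-thiol, K2CO3, NaI (cat.), DMF, 50 °C
Reagents that add atoms: 1-phenyl-1H-tetrazole-5-thiol, Sc1nnnn1-c1ccccc1
Why: Iodide-assisted SN2 displacement of the primary chloride by the soft, weakly basic tetrazolethiolate should spare the hindered di-tertiary peroxide and the methyl ester and involves no stereocentre.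

Step 6
Reactants: 11 methyl 2-[(3R,5S)-3,5-dimethyl-5-[9-[(1-phenyl-1H-tetrazol-5-yl)sulfanyl]nonyl]-1,2-dioxolan-3-yl]acetate
Product: 12 methyl 2-[(3R,5S)-3,5-dimethyl-5-[9-[(1-phenyl-1H-tetrazol-5-yl)sulfonyl]nonyl]-1,2-dioxolan-3-yl]acetate
Conditions: (NH4)6Mo7O24·4H2O (cat.), 30% H2O2, EtOH, 0 °C → rt
Reagents that add atoms: hydrogen peroxide, OO
Why: Molybdate-catalysed oxidation of a sulfide to the sulfone with H2O2 is an electrophilic oxidation to which dialkyl peroxides and esters are inert.

Step 7
Reactants: 12 methyl 2-[(3R,5S)-3,5-dimethyl-5-[9-[(1-phenyl-1H-tetrazol-5-yl)sulfonyl]nonyl]-1,2-dioxolan-3-yl]acetate; 13 (2E,4E)-hepta-2,4-dienal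
Product: 14 methyl 2-[(3R,5S)-5-[(9E,11E,13E)-hexadeca-9,11,13-trien-1-yl]-3,5-dimethyl-1,2-dioxolan-3-yl]acetate
Conditions: 13 (1.5 equiv), KN(SiMe3)2 (1.1 equiv, added last), DME, –60 °C → rt, dark, argon
Reagents that add atoms: none
Why: Julia–Kocienski olefination of an alkyl 1-phenyltetrazolyl sulfone with a conjugated aldehyde under potassium amide/DME conditions should give the new C9=C10 bond with E geometry after Smiles rearrangement and loss of SO2 and tetrazololate, while the 2E,4E geometry of 13 is carried over and the sulfone C–H is deprotonated in preference to the hindered ester α-CH2.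

Step 8
Reactants: 14 methyl 2-[(3R,5S)-5-[(9E,11E,13E)-hexadeca-9,11,13-trien-1-yl]-3,5-dimethyl-1,2-dioxolan-3-yl]acetate
Product: 15 2-[(3R,5S)-5-[(9E,11E,13E)-hexadeca-9,11,13-trien-1-yl]-3,5-dimethyl-1,2-dioxolan-3-yl]acetic acid
Conditions: LiOH·H2O, THF/H2O, 0 °C → rt; then 1 M HCl to pH 3–4, 0 °C, dark
Reagents that add atoms: lithium hydroxide, [Li+].[OH-]
Why: Saponification of the methyl ester should be clean because both peroxide carbons are quaternary, which excludes Kornblum–DeLaMare fragmentation, and the triene does not react with aqueous hydroxide.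

**Compound list**
1 | 1-bromo-8-chlorooctane | ClCCCCCCCCBr | starting material
2 | 2-methylallylmagnesium chloride | C=C(C)C[Mg]Cl | starting material
3 | 11-chloro-2-methylundec-1-ene | C=C(C)CCCCCCCCCCl | intermediate
4 | 11-chloroundecan-2-one O-oxide (transient carbonyl oxide) | CC(=[O+][O-])CCCCCCCCCCl | intermediate
5 | 11-chloro-2-hydroperoxy-2-methoxyundecane | COC(C)(OO)CCCCCCCCCCl | intermediate
6 | [(11-chloro-2-methoxyundecan-2-yl)peroxy]triethylsilane | CC[Si](CC)(CC)OOC(C)(OC)CCCCCCCCCCl | intermediate
7 | methyl 3-methylbut-3-enoate | C=C(C)CC(=O)OC | starting material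
8 | (11-chloroundecan-2-ylidene)(triethylsilyloxy)oxonium (transient peroxycarbenium ion) | CC(=[O+]O[Si](CC)(CC)CC)CCCCCCCCCCl | intermediate
9 | (4S)-13-chloro-1-methoxy-2,4-dimethyl-1-oxo-4-(triethylsilylperoxy)tridecan-2-ylium (transient tertiary carbocation) | ClCCCCCCCCC[C@@](C)(C[C+](C)CC(=O)OC)OO[Si](CC)(CC)CC | intermediate
10 | methyl 2-[(3R,5S)-5-(9-chlorononyl)-3,5-dimethyl-1,2-dioxolan-3-yl]acetate | ClCCCCCCCCC[C@@]1(C)C[C@](C)(CC(=O)OC)OO1 | intermediate
11 | methyl 2-[(3R,5S)-3,5-dimethyl-5-[9-[(1-phenyl-1H-tetrazol-5-yl)sulfanyl]nonyl]-1,2-dioxolan-3-yl]acetate | c1ccccc1-n1nnnc1SCCCCCCCCC[C@@]2(C)C[C@](C)(CC(=O)OC)OO2 | intermediate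
12 | methyl 2-[(3R,5S)-3,5-dimethyl-5-[9-[(1-phenyl-1H-tetrazol-5-yl)sulfonyl]nonyl]-1,2-dioxolan-3-yl]acetate | c1ccccc1-n1nnnc1S(=O)(=O)CCCCCCCCC[C@@]2(C)C[C@](C)(CC(=O)OC)OO2 | intermediate
13 | (2E,4E)-hepta-2,4-dienal | CC/C=C/C=C/C=O | starting material
14 | methyl 2-[(3R,5S)-5-[(9E,11E,13E)-hexadeca-9,11,13-trien-1-yl]-3,5-dimethyl-1,2-dioxolan-3-yl]acetate | CC/C=C/C=C/C=C/CCCCCCCC[C@@]1(C)C[C@](C)(CC(=O)OC)OO1 | intermediate
15 | 2-[(3R,5S)-5-[(9E,11E,13E)-hexadeca-9,11,13-trien-1-yl]-3,5-dimethyl-1,2-dioxolan-3-yl]acetic acid | CC/C=C/C=C/C=C/CCCCCCCC[C@@]1(C)C[C@](C)(CC(=O)O)OO1 | target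

**Step count**
Total: 8 steps. Longest linear sequence: 8 steps (1 → 15).

**Steps most likely to fail**

1. Step 4. The chiral anion may fail to discriminate the two faces of the peroxycarbenium ion, giving low enantio- or trans/cis selectivity, or the weak silyl Lewis acid may not turn over. The fallback sets out from 6 and 7 and uses the established achiral conditions (SnCl4, CH2Cl2, –78 °C). These should give all four stereoisomers: 10, its enantiomer methyl 2-[(3S,5R)-5-(9-chlorononyl)-3,5-dimethyl-1,2-dioxolan-3-yl]acetate F1, and the two cis isomers methyl 2-[(3R,5R)-5-(9-chlorononyl)-3,5-dimethyl-1,2-dioxolan-3-yl]acetate F2 and methyl 2-[(3S,5S)-5-(9-chlorononyl)-3,5-dimethyl-1,2-dioxolan-3-yl]acetate F3. The cis pair would be removed by preparative HPLC on silica, and the trans racemate resolved by preparative HPLC on a cellulose tris(3,5-dimethylphenylcarbamate) phase, with the absolute configuration assigned on a crystalline derivative. The fallback comes back to the route at 10; the same chiral-phase separation would also polish material of incomplete enantiomeric purity from the catalytic step.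

2. Step 7. The amide base or the sulfonyl carbanion may deprotonate next to the ester, and β-elimination would then open the peroxide ring; E-selectivity at the new double bond may also erode. The fallback sets out from sulfide 11 and removes the enolisable ester before any strong base is used. Saponification (LiOH, THF/H2O) should give 2-[(3R,5S)-3,5-dimethyl-5-[9-[(1-phenyl-1H-tetrazol-5-yl)sulfanyl]nonyl]-1,2-dioxolan-3-yl]acetic acid F4, done at the sulfide stage because the tetrazolyl sulfone is open to ipso attack by hydroxide. Molybdate/H2O2 oxidation should then give 2-[(3R,5S)-3,5-dimethyl-5-[9-[(1-phenyl-1H-tetrazol-5-yl)sulfonyl]nonyl]-1,2-dioxolan-3-yl]acetic acid F5. Its potassium carboxylate cannot enolise towards the peroxide, and olefination with 13 and 2.1 equiv of KN(SiMe3)2 would come back to the route directly at 15.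

3. Step 5. Substitution at the primary chloride may be slow, and at the temperature then required the thiolate may attack the O–O bond reductively. The fallback sets out from chloroalkene 3 and introduces sulfur before any peroxide exists. The same thiol/K2CO3/NaI conditions should give 5-[(10-methylundec-10-en-1-yl)sulfanyl]-1-phenyl-1H-tetrazole F6, and molybdate/H2O2 should give 5-[(10-methylundec-10-en-1-yl)sulfonyl]-1-phenyl-1H-tetrazole F7. Ozonolysis in methanol should give 5-[(10-hydroperoxy-10-methoxyundecyl)sulfonyl]-1-phenyl-1H-tetrazole F8, and silylation should give 5-[[10-methoxy-10-(triethylsilylperoxy)undecyl]sulfonyl]-1-phenyl-1H-tetrazole F9. Annulation of F9 with 7 as in step 4 would come back to the route at 12.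

**Further compounds**
F1 | step 4 | methyl 2-[(3S,5R)-5-(9-chlorononyl)-3,5-dimethyl-1,2-dioxolan-3-yl]acetate | ClCCCCCCCCC[C@]1(C)C[C@@](C)(CC(=O)OC)OO1
F2 | step 4 | methyl 2-[(3R,5R)-5-(9-chlorononyl)-3,5-dimethyl-1,2-dioxolan-3-yl]acetate | ClCCCCCCCCC[C@]1(C)C[C@](C)(CC(=O)OC)OO1
F3 | step 4 | methyl 2-[(3S,5S)-5-(9-chlorononyl)-3,5-dimethyl-1,2-dioxolan-3-yl]acetate | ClCCCCCCCCC[C@@]1(C)C[C@@](C)(CC(=O)OC)OO1
F4 | step 7 | 2-[(3R,5S)-3,5-dimethyl-5-[9-[(1-phenyl-1H-tetrazol-5-yl)sulfanyl]nonyl]-1,2-dioxolan-3-yl]acetic acid | c1ccccc1-n1nnnc1SCCCCCCCCC[C@@]2(C)C[C@](C)(CC(=O)O)OO2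
F5 | step 7 | 2-[(3R,5S)-3,5-dimethyl-5-[9-[(1-phenyl-1H-tetrazol-5-yl)sulfonyl]nonyl]-1,2-dioxolan-3-yl]acetic acid | c1ccccc1-n1nnnc1S(=O)(=O)CCCCCCCCC[C@@]2(C)C[C@](C)(CC(=O)O)OO2
F6 | step 5 | 5-[(10-methylundec-10-en-1-yl)sulfanyl]-1-phenyl-1H-tetrazole | C=C(C)CCCCCCCCCSc1nnnn1-c1ccccc1
F7 | step 5 | 5-[(10-methylundec-10-en-1-yl)sulfonyl]-1-phenyl-1H-tetrazole | C=C(C)CCCCCCCCCS(=O)(=O)c1nnnn1-c1ccccc1
F8 | step 5 | 5-[(10-hydroperoxy-10-methoxyundecyl)sulfonyl]-1-phenyl-1H-tetrazole | COC(C)(OO)CCCCCCCCCS(=O)(=O)c1nnnn1-c1ccccc1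
F9 | step 5 | 5-[[10-methoxy-10-(triethylsilylperoxy)undecyl]sulfonyl]-1-phenyl-1H-tetrazole | CC[Si](CC)(CC)OOC(C)(OC)CCCCCCCCCS(=O)(=O)c1nnnn1-c1ccccc1
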